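Abbreviations used throughout: TBS = tert-butyldimethylsilyl, Ipc = isopinocampheyl. Carbon numbers are those of the target **48**: C1 is the lactone carbonyl, C41 the carbinol carbon that carries the ring oxygen, C42–C50 the side chain.

## The problem

Compound 48 is a 42-membered macrolactone (C1–C41 plus the ring oxygen) with a C42–C50 side chain: fifty skeletal carbons, fifteen stereocentres, twelve free hydroxyls and four stereodefined double bonds. The stereocentres fall into four clusters separated by methylene runs: the all-anti 1,3-hexaol C7–C17 with the anti,syn triad C17–C18–C19; the 1,5-related carbinols C23, C27 and C31; the syn,syn triad C41–C43; and the lone carbinol C49. Inside the polyol a centre can direct its neighbour, but C19→C23 (across the (Z)-C20=C21 olefin), C23→C27→C31 and everything east of C31 lie beyond ordinary 1,2- or 1,3-induction.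

Two features make a short plan possible. First, C19–C23 is a (Z)-pent-2-ene-1,5-diol: C19 is an allylic and C23 a homoallylic carbinol in 1,5-syn relation, the exact product pattern of a one-pot double allylboration. The same unit recurs in saturated form at C27–C31. Second, the segment C5–C15 has a local C2 axis through C10, so C7/C13 and C9/C11 are pairwise homotopic.

The ring is too large to give any conformational help and must be closed in the presence of thirteen oxygens, of which only O41 may be acylated. The fragile groups are the (2E,4Z)-4-methyl-dienoate (the 4Z bond isomerises under basic, nucleophilic or radical conditions), the two isolated (Z)-olefins (no late hydrogenation is possible), and the C41 ester beside the C43 hydroxyl (acyl migration under base).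

## Retrosynthesis

**48 ⇒ 47.** Only ten TBS ethers are removed at the end. The hydroxyls at C19 and C23 are never protected, because they are created late and nothing after their creation needs them masked.

**47 ⇒ 46 (cut C3–C4).** The ring is opened at the diene σ-bond and not at the lactone C–O bond. Forward, a (Z)-vinyl iodide at C4 adds to a C41 acrylate in an intramolecular Heck reaction. This makes the sensitive (2E,4Z)-diene in the ring-closing step itself. It also removes the need to single out O41 at the seco stage, since the acrylate is put on when O41 is the only free hydroxyl in its fragment. The precursor 46 is acyclic and carries a two-carbon ester in place of the dienoic acid.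

**46 ⇒ 15 + 43 + 33 (cut C19–C20 and C22–C23; key step).** The (Z)-ene-1,5-diol is taken apart into the west aldehyde 15 (C4–C19, seven stereocentres), the east aldehyde 43 (C23–C50, six stereocentres) and the three-carbon allenylboronate 33, which supplies C20–C22 through the γ-borylallylborane 44. Against an alkyne linchpin or an olefination at C20=C21, this cut forms two C–C bonds, both carbinols and the olefin geometry in one flask. It also lets C19 dictate C23, which no neighbouring group could do. The forward reaction must differentiate the two aldehydes, which is done by the order of addition, and must place the C19-bearing substituent axial in the second allylboration.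

**43 ⇒ 25 + 38 (cut C37–C38).** The (Z)-C38=C39 olefin is traced to an alkyne (40), made by alkylating the acetylide of alkynol 25 with bromide 38. The cut is placed at an sp–sp3 bond between two methylene-flanked carbons, far from any stereocentre. O41 is born free in 25 and stays the only free hydroxyl until it is acrylated (42). The C23 aldehyde travels as a dimethyl acetal.

**38 ⇒ 27 + 29 + 33 (cut C27–C28 and C30–C31).** The same double allylboration is used again, now with two achiral aldehydes, so that C31 and C27 come from the Ipc groups alone. 7-Bromoheptanal 29 is added first and 5,5-dimethoxypentanal 27 second. Because the two carbinols of a 1,5-syn diol exchange roles when the order of the aldehydes is reversed, this order calls for the antipodal borane, (−)-Ipc2BH, and hence for 34, the enantiomer of 44. The (Z)-olefin of 36 lies at C29=C30 and is hydrogenated after silylation (37), so either order would lead to 38. The order is chosen so that 27, the cheaper and more volatile aldehyde, is the one used in excess in the slow second allylboration. Two remote stereocentres come from two one-step aldehydes.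

**25 ⇒ 24 ⇒ 21 ⇒ 19 ⇒ 16 + 17.** The syn,syn triad is built outward from C49, which is bought as (R)-methyloxirane 17. A (Z)-crotylboration of 21 sets C42/C43, and a catalysed propargylation of 24 sets C41 and delivers C38–C40.

**15 ⇒ 9 ⇒ 8 ⇒ 1.** C17/C18 and C15 come from crotyl- and allylboration of aldehydes 12 and 9. Aldehyde 9 is the mono-olefination product of the C2-symmetric dialdehyde 8 (C5–C15). Because the two termini of 8 are homotopic, any single olefination gives the same compound. Dialdehyde 8 is reached in six steps from propane-1,3-diol 1 by two rounds of two-directional allylation (2, 6), each round setting two carbinols at once.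

## Roads not taken

**Alternative 1:** (the obvious one) Cut the lactone C1–O41 bond and assemble the chain linearly, with an acetylide linchpin at C20–C21 (aldehyde addition at C19, epoxide opening at C22) followed by semihydrogenation. The forward key step is a Yamaguchi macrolactonisation of seco acid A1. Three things speak against it. A1 must have O41 as its only free hydroxyl among thirteen, which costs an orthogonal protecting-group pair and two unmasking steps. The (2E,4Z)-dienoic acid must be carried through the assembly and then activated as a mixed anhydride with DMAP, conditions under which reversible conjugate addition and dienolate formation isomerise the 4Z bond. And C19 and C23 need two independent asymmetric operations plus a partial hydrogenation, where the chosen plan uses one flask.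

**Alternative 2:** Cut C38–C39 by ring-closing alkyne metathesis of diyne ester A2, using a molybdenum alkylidyne such as Mo(≡C-C6H4-4-OMe)(OSiPh3)3, to give cycloalkyne A3, then semihydrogenate. The closure itself is reliable at a site this remote. However, the (Z)-olefin must then be made by partial hydrogenation of A3 in the presence of the conjugated dienoate and the C20 olefin. Two methyl-capped alkynes add steps. The complete dienoic acid must again be esterified intermolecularly onto the hindered O41. The plan solves ring closure but none of the stereochemical problem.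

**Alternative 3:** Cut C8–C9, C9–C10, C14–C15 and C15–C16 by a five-component dithiane linchpin coupling. Two lithiated silyl dithianes and two terminal homoallylic epoxides are joined around the C2-symmetric bis-epoxide A4 to give bis-dithiane A5, followed by dithiane removal and a two-directional 1,3-anti reduction. This sets six carbinols from three bought or made epoxide centres. Its drawbacks are that the symmetric termini of A5 cannot carry the C18 methyl, which would have to be added later by enolate alkylation after a statistical end differentiation. A4 needs its own asymmetric synthesis, and dithiane hydrolysis adds heavy-metal or iodine steps. The chosen route reaches an equivalent C2-symmetric tetraol in six steps from propane-1,3-diol and breaks the symmetry with a bond-forming step.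

Key step: step 31

Assumption: the antipodes named for Cl,MeO-BIPHEP (steps 1 and 4) and TRIP (step 20) follow the sense of induction known for unbranched aliphatic substrates; if either proves opposite, the other antipode is used and nothing else changes.

## Steps

**West half (C4–C19)**

Step 1
Reactants: 1 propane-1,3-diol
Product: 2 (4R,6R)-nona-1,8-diene-4,6-diol
Conditions: allyl acetate, [Ir(cod)Cl]2 (cat.), (R)-Cl,MeO-BIPHEP, 4-chloro-3-nitrobenzoic acid (cat.), Cs2CO3 (cat.), 1,4-dioxane, 90 °C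
Reagents that add atoms: allyl acetate, C=CCOC(C)=O
Why: Two-directional iridium-catalysed transfer-hydrogenative allylation from the alcohol oxidation level (Krische allylation); both carbinols (C9, C11) are set by the catalyst, and the minor enantiomer is diverted into the meso diastereomer, so the C2-symmetric anti diol should be essentially enantiopure.

Step 2
Reactants: 2 (4R,6R)-nona-1,8-diene-4,6-diol
Product: 3 (4R,6R)-4,6-bis(TBSO)nona-1,8-diene
Conditions: TBSCl, imidazole, DMF, 25 °C
Reagents that add atoms: tert-butyldimethylsilyl chloride, CC(C)(C)[Si](C)(C)Cl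
Why: Standard silylation of unhindered secondary alcohols; TBS is chosen because every later step up to the final fluoride treatment tolerates it.

Step 3
Reactants: 3 (4R,6R)-4,6-bis(TBSO)nona-1,8-diene
Product: 5 (3R,5R)-3,5-bis(TBSO)heptane-1,7-diol, via dialdehyde 4 (not isolated)
Conditions: O3, CH2Cl2, −78 °C; Me2S; then NaBH4, MeOH, 0 °C
Reagents that add atoms: ozone, [O-][O+]=O
Why: Ozonolysis of both terminal olefins and in-situ reduction returns the chain to the alcohol oxidation level needed for the next allylation; no stereocentre is touched.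

Step 4
Reactants: 5 (3R,5R)-3,5-bis(TBSO)heptane-1,7-diol
Product: 6 (4S,6R,8R,10S)-6,8-bis(TBSO)trideca-1,12-diene-4,10-diol
Conditions: allyl acetate, [Ir(cod)Cl]2 (cat.), (S)-Cl,MeO-BIPHEP, 4-chloro-3-nitrobenzoic acid (cat.), Cs2CO3 (cat.), 1,4-dioxane, 100 °C
Reagents that add atoms: allyl acetate, C=CCOC(C)=O
Why: Second two-directional Krische allylation; the antipodal ligand sets C7 and C13 anti to C9 and C11 by catalyst control, giving the all-anti, C2-symmetric tetraol pattern.

Step 5
Reactants: 6 (4S,6R,8R,10S)-6,8-bis(TBSO)trideca-1,12-diene-4,10-diol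
Product: 7 (4S,6R,8R,10S)-4,6,8,10-tetrakis(TBSO)trideca-1,12-diene
Conditions: TBSOTf, 2,6-lutidine, CH2Cl2, −78 → 0 °C
Reagents that add atoms: tert-butyldimethylsilyl triflate, CC(C)(C)[Si](C)(C)OS(=O)(=O)C(F)(F)F
Why: Silylation of the two homotopic secondary alcohols; the triflate is used because the carbinols are flanked by silyloxy groups.

Step 6
Reactants: 7 (4S,6R,8R,10S)-4,6,8,10-tetrakis(TBSO)trideca-1,12-diene
Product: 8 (3R,5S,7S,9R)-3,5,7,9-tetrakis(TBSO)undecanedial (C5–C15)
Conditions: O3, CH2Cl2, −78 °C; PPh3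
Reagents that add atoms: ozone, [O-][O+]=O
Why: Ozonolysis with reductive work-up; the β-silyloxy dialdehyde is used without chromatography to avoid elimination.

Step 7
Reactants: 8 (3R,5S,7S,9R)-3,5,7,9-tetrakis(TBSO)undecanedial (two-fold excess)
Product: 9 (Z)-12-iodo-3,5,7,9-tetrakis(TBSO)tridec-11-enal (C15–C4; carbinol centres as in 8)
Conditions: EtPPh3I, n-BuLi, THF, 25 °C; I2, −78 °C; NaN(SiMe3)2, −20 °C; then added to 8, −78 °C
Reagents that add atoms: ethyltriphenylphosphonium iodide, CC[P+](c1ccccc1)(c1ccccc1)c1ccccc1.[I-]; iodine, II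
Why: Stork–Zhao olefination: the α-iodo ylide reacts under kinetic control to give the (Z)-2-iodoalkene (iodine cis to C6), which fixes the future 4Z geometry. The two formyl groups of 8 are homotopic, so mono-olefination gives a single compound; the step is deliberately statistical, run with excess 8, which is recovered and recycled.

Step 8
Reactants: 9 (Z)-12-iodo-3,5,7,9-tetrakis(TBSO)tridec-11-enal
Product: 10 (Z)-15-iodo-6,8,10,12-tetrakis(TBSO)hexadeca-1,14-dien-4-ol (new carbinol C15, anti to C13)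
Conditions: (+)-Ipc2BOMe, allylmagnesium bromide, Et2O, 0 → 25 °C; then 9, −78 °C; NaOH, H2O2, 0 °C
Reagents that add atoms: allylmagnesium bromide, C=CC[Mg]Br
Why: Brown allylation; the (−)-α-pinene-derived reagent attacks the Re face of the aldehyde through a chair transition state, setting C15 by reagent control. The vinyl iodide is inert to allylboranes and to the cold peroxide work-up.

Step 9
Reactants: 10 (Z)-15-iodo-6,8,10,12-tetrakis(TBSO)hexadeca-1,14-dien-4-ol
Product: 11 (Z)-15-iodo-4,6,8,10,12-pentakis(TBSO)hexadeca-1,14-diene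
Conditions: TBSOTf, 2,6-lutidine, CH2Cl2, −78 → 0 °C
Reagents that add atoms: tert-butyldimethylsilyl triflate, CC(C)(C)[Si](C)(C)OS(=O)(=O)C(F)(F)F
Why: Routine protection of the new carbinol before oxidative cleavage.

Step 10
Reactants: 11 (Z)-15-iodo-4,6,8,10,12-pentakis(TBSO)hexadeca-1,14-diene
Product: 12 (Z)-14-iodo-3,5,7,9,11-pentakis(TBSO)pentadec-13-enal (C17–C4)
Conditions: OsO4 (cat.), NaIO4, 2,6-lutidine, dioxane/H2O, 25 °C
Reagents that add atoms: sodium periodate, [Na+].[O-]I(=O)(=O)=O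
Why: Lemieux–Johnson cleavage; the monosubstituted olefin is dihydroxylated far faster than the hindered, electron-poor iodoalkene, which ozone would not spare.

Step 11
Reactants: 12 (Z)-14-iodo-3,5,7,9,11-pentakis(TBSO)pentadec-13-enal
Product: 13 (Z)-17-iodo-3-methyl-6,8,10,12,14-pentakis(TBSO)octadeca-1,16-dien-4-ol (C17 carbinol, C18 methyl; 3,4-anti)
Conditions: (E)-but-2-ene, KOtBu, n-BuLi, THF, −78 → −45 °C; (−)-Ipc2BOMe, −78 °C; BF3·OEt2; then 12, −78 °C; NaOH, H2O2, 0 °C
Reagents that add atoms: (E)-but-2-ene, C/C=C/C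
Why: Brown crotylation; the (E)-crotylborane gives the anti C17/C18 relation through the chair transition state, and the (+)-α-pinene-derived Ipc groups direct Si-face attack, making C17 anti to C15.

Step 12
Reactants: 13 (Z)-17-iodo-3-methyl-6,8,10,12,14-pentakis(TBSO)octadeca-1,16-dien-4-ol
Product: 14 (Z)-17-iodo-3-methyl-4,6,8,10,12,14-hexakis(TBSO)octadeca-1,16-diene
Conditions: TBSOTf, 2,6-lutidine, CH2Cl2, 0 °C
Reagents that add atoms: tert-butyldimethylsilyl triflate, CC(C)(C)[Si](C)(C)OS(=O)(=O)C(F)(F)F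
Why: Protection of the hindered C17 carbinol; the triflate is needed next to the methyl-bearing C18.

Step 13
Reactants: 14 (Z)-17-iodo-3-methyl-4,6,8,10,12,14-hexakis(TBSO)octadeca-1,16-diene
Product: 15 (Z)-16-iodo-2-methyl-3,5,7,9,11,13-hexakis(TBSO)heptadec-15-enal (west aldehyde, C19–C4; C7–C18 as in 48)
Conditions: OsO4 (cat.), NaIO4, 2,6-lutidine, dioxane/H2O, 25 °C
Reagents that add atoms: sodium periodate, [Na+].[O-]I(=O)(=O)=O
Why: Lemieux–Johnson cleavage of the terminal vinyl group as in step 10; the buffered medium protects the α-stereocentre C18, and the aldehyde is used at once.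

**Side-chain piece (C38–C50)**

Step 14
Reactants: 16 6-bromohex-1-ene; 17 (R)-2-methyloxirane
Product: 19 (R)-non-8-en-2-ol, via hex-5-enylmagnesium bromide 18 (not isolated)
Conditions: Mg, THF; CuI (cat.), 17, −30 → 0 °C
Reagents that add atoms: none
Why: Copper-catalysed Grignard opening of the epoxide at its CH2 terminus; C49 is bought and is not touched.

Step 15
Reactants: 19 (R)-non-8-en-2-ol
Product: 20 (R)-2-(TBSO)non-8-ene
Conditions: TBSCl, imidazole, DMF, 25 °C
Reagents that add atoms: tert-butyldimethylsilyl chloride, CC(C)(C)[Si](C)(C)Cl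
Why: Routine silylation.

Step 16
Reactants: 20 (R)-2-(TBSO)non-8-ene
Product: 21 (R)-7-(TBSO)octanal (C43–C50)
Conditions: O3, CH2Cl2, −78 °C; PPh3
Reagents that add atoms: ozone, [O-][O+]=O
Why: Ozonolysis of the terminal olefin gives the C43 aldehyde.

Step 17
Reactants: 21 (R)-7-(TBSO)octanal
Product: 22 (3R,4R,10R)-10-(TBSO)-3-methylundec-1-en-4-ol (C42/C43 syn)
Conditions: (Z)-but-2-ene, KOtBu, n-BuLi, THF, −78 → −45 °C; (−)-Ipc2BOMe, −78 °C; BF3·OEt2; then 21, −78 °C; NaOH, H2O2, 0 °C
Reagents that add atoms: (Z)-but-2-ene, C/C=C\C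
Why: Brown crotylation; the (Z)-crotylborane gives the syn C42/C43 pair, and the (+)-α-pinene-derived Ipc groups (Si-face attack) fix the absolute configuration.

Step 18
Reactants: 22 (3R,4R,10R)-10-(TBSO)-3-methylundec-1-en-4-ol
Product: 23 (3R,4R,10R)-4,10-bis(TBSO)-3-methylundec-1-ene
Conditions: TBSOTf, 2,6-lutidine, CH2Cl2, −78 → 0 °C
Reagents that add atoms: tert-butyldimethylsilyl triflate, CC(C)(C)[Si](C)(C)OS(=O)(=O)C(F)(F)F
Why: Routine protection of O43, so that O41, made next, is the only free hydroxyl.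

Step 19
Reactants: 23 (3R,4R,10R)-4,10-bis(TBSO)-3-methylundec-1-ene
Product: 24 (2S,3R,9R)-3,9-bis(TBSO)-2-methyldecanal (C41–C50)
Conditions: O3, CH2Cl2, −78 °C; PPh3
Reagents that add atoms: ozone, [O-][O+]=O
Why: Ozonolysis gives the α-methyl-β-silyloxy aldehyde, used directly to avoid epimerisation at C42.

Step 20
Reactants: 24 (2S,3R,9R)-3,9-bis(TBSO)-2-methyldecanal
Product: 25 (4S,5R,6R,12R)-6,12-bis(TBSO)-5-methyltridec-1-yn-4-ol (C38–C50; C41–C43 syn,syn)
Conditions: allenylboronic acid pinacol ester, (S)-TRIP (cat.), 4 Å molecular sieves, toluene, −20 °C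
Reagents that add atoms: allenylboronic acid pinacol ester, C=C=CB1OC(C)(C)C(C)(C)O1
Why: Brønsted-acid-catalysed propargylboration through a six-membered transition state (SE2′ at the allenyl boronate); the catalyst directs Si-face attack, which is also the Felkin face of the 2,3-syn aldehyde, so C41 is set syn to C42 with reagent and substrate matched. O41 emerges as the only free hydroxyl.

**East half (C23–C50)**

Step 21
Reactants: 26 cyclopentene
Product: 27 5,5-dimethoxypentanal (C23–C27)
Conditions: O3, CH2Cl2/MeOH, −78 °C; TsOH (cat.), 25 °C; NaHCO3; Me2S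
Reagents that add atoms: ozone, [O-][O+]=O; methanol, CO
Why: Ozonolysis in methanol with acid then reductive work-up differentiates the two termini of the cycloalkene in one step (aldehyde from the carbonyl oxide end, acetal from the other).

Step 22
Reactants: 28 7-bromoheptan-1-ol
Product: 29 7-bromoheptanal (C31–C37)
Conditions: TEMPO (cat.), PhI(OAc)2, CH2Cl2, 25 °C
Reagents that add atoms: none
Why: Oxoammonium oxidation of a primary alcohol to the aldehyde without over-oxidation; the bromide is untouched.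

Step 23
Reactants: 30 3-bromoprop-1-yne; 31 1,1,2,2-tetraphenylethane-1,2-diol
Product: 33 4,4,5,5-tetraphenyl-2-(propa-1,2-dienyl)-1,3,2-dioxaborolane, via dimethyl allenylboronate 32 (not isolated)
Conditions: Mg, HgCl2 (cat.), Et2O, 0 °C; B(OMe)3, −78 °C; HCl/Et2O; then 31, 4 Å molecular sieves, 25 °C
Reagents that add atoms: trimethyl borate, COB(OC)OC
Why: The propargyl/allenyl Grignard reagent adds to the borate with propargyl-to-allenyl transposition; ester exchange with the hindered diol gives the bulky boronate on which the (Z)-selectivity of steps 24 and 31 depends.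

Step 24
Reactants: 33 4,4,5,5-tetraphenyl-2-(propa-1,2-dienyl)-1,3,2-dioxaborolane; 29 7-bromoheptanal; 27 5,5-dimethoxypentanal
Product: 36 (5S,9R,Z)-15-bromo-1,1-dimethoxypentadec-7-ene-5,9-diol (C23–C37; C27 and C31 carbinols), via γ-borylallylborane 34 (not isolated), via borinate allylboronate 35 (not isolated)
Conditions: (−)-Ipc2BH, 33, CH2Cl2, 0 → 25 °C; 29 (limiting), −78 °C; then 27 (excess), −78 → 25 °C; pH 7 buffer, H2O2, MeOH, 0 °C
Reagents that add atoms: none
Why: One-pot double allylboration with the (+)-α-pinene-derived borane: 34 adds to 29 through its dialkylborane terminus (C31 set by the Ipc groups, Si face), and the resulting α-substituted allylboronate 35 adds to 27 with its α-substituent axial, which gives the (Z)-C29=C30 olefin and transfers chirality to C27 (1,5-syn). The olefin is removed in step 26, so the order of the aldehydes is free; 29 is put first so that the cheap, volatile 27 is the aldehyde used in excess in the slow second allylboration, and this order is what calls for the borane antipodal to that of step 31.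

Step 25
Reactants: 36 (5S,9R,Z)-15-bromo-1,1-dimethoxypentadec-7-ene-5,9-diol
Product: 37 (5S,9R,Z)-15-bromo-5,9-bis(TBSO)-1,1-dimethoxypentadec-7-ene
Conditions: TBSCl, imidazole, DMAP (cat.), DMF, 25 °C
Reagents that add atoms: tert-butyldimethylsilyl chloride, CC(C)(C)[Si](C)(C)Cl
Why: Chloride/imidazole is used instead of the triflate so that the dimethyl acetal is not activated; at room temperature the primary bromide is not alkylated by imidazole at a competitive rate.

Step 26
Reactants: 37 (5S,9R,Z)-15-bromo-5,9-bis(TBSO)-1,1-dimethoxypentadec-7-ene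
Product: 38 (5R,9R)-15-bromo-5,9-bis(TBSO)-1,1-dimethoxypentadecane
Conditions: H2 (1 atm), Pt/C, EtOAc, 25 °C
Reagents that add atoms: none
Why: Heterogeneous hydrogenation of the only olefin in the molecule; platinum in a neutral solvent leaves the primary bromide, acetal and silyl ethers intact, and neither carbinol centre is touched.

Step 27
Reactants: 25 (4S,5R,6R,12R)-6,12-bis(TBSO)-5-methyltridec-1-yn-4-ol; 38 (5R,9R)-15-bromo-5,9-bis(TBSO)-1,1-dimethoxypentadecane
Product: 40 C23–C50 alkynol (C23 dimethyl acetal; TBS ethers at O27, O31, O43, O49; C38≡C39; free O41-H), via dilithio alkynolate 39 (not isolated)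
Conditions: 25, n-BuLi (2.1 equiv), THF/HMPA, −78 → −20 °C; then 38, −20 → 25 °C
Reagents that add atoms: none
Why: Alkylation of a lithium acetylide with a primary bromide in a dipolar medium (SN2); the lithium alkoxide is far less nucleophilic than the acetylide, so O41 needs no protection.

Step 28
Reactants: 40 C23–C50 alkynol
Product: 41 C23–C50 (Z)-C38-alkenol (free O41-H)
Conditions: H2 (1 atm), Pd/CaCO3 poisoned with Pb(OAc)2 (Lindlar catalyst), quinoline, EtOAc, 25 °C
Reagents that add atoms: none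
Why: Lindlar semihydrogenation gives the (Z)-olefin by syn addition; it is done here because no other reducible group is yet present.

Step 29
Reactants: 41 C23–C50 (Z)-C38-alkenol
Product: 42 C41 acrylate of 41
Conditions: acryloyl chloride, iPr2NEt, DMAP (cat.), CH2Cl2, −20 → 0 °C
Reagents that add atoms: acryloyl chloride, C=CC(=O)Cl
Why: Acylation of the only free hydroxyl; the future C1–C3 unit is attached intermolecularly, so no late discrimination among hydroxyls is needed.

Step 30
Reactants: 42 C41 acrylate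
Product: 43 east aldehyde (C23 aldehyde; TBS ethers at O27, O31, O43, O49; (Z)-C38 olefin; C41 acrylate)
Conditions: pyridinium p-toluenesulfonate (cat.), acetone/H2O, 45 °C
Reagents that add atoms: water, O
Why: Mild transacetalisation/hydrolysis of an aliphatic dimethyl acetal; secondary TBS ethers and the acrylate survive these conditions.

**Union, ring closure and deprotection**

Step 31
Reactants: 33 4,4,5,5-tetraphenyl-2-(propa-1,2-dienyl)-1,3,2-dioxaborolane; 15 west aldehyde; 43 east aldehyde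
Product: 46 seco (Z)-ene-diol (C4 vinyl iodide to C41 acrylate; free O19-H and O23-H; ten TBS ethers), via enantiomeric γ-borylallylborane 44 (not isolated), via borinate allylboronate 45 (not isolated)
Conditions: (+)-Ipc2BH, 33, CH2Cl2, 0 → 25 °C; 15, −78 °C; then 43, −78 → 25 °C, 48 h; pH 7 buffer, H2O2, MeOH, 0 °C
Reagents that add atoms: none
Why: Hydroboration of allene 33 at its terminal double bond with the (−)-α-pinene-derived borane, followed by 1,3-boratropic equilibration, should give the (E)-γ-borylallylborane 44 (the Ipc antipode of 34); at −78 °C only its dialkylborane terminus reacts with 15 through a chair transition state, giving 45 with C19 set by the Ipc groups (Re-face attack, reinforced by the Felkin preference of the 2,3-anti α-methyl-β-silyloxy aldehyde, hence C18/C19 syn) and the boron-bearing C20 anti to O19 because the (E)-γ-boryl group sits equatorial. On warming, the α-substituted allylboronate 45 adds to 43 in a second chair in which the bulky tetraphenyl dioxaborolane forces the C19-bearing substituent on C20 axial; that one preference fixes both the (Z) geometry of C20=C21 and, by 1,3-transfer of the C20 configuration, the configuration of C23 (1,5-syn to C19), which the unbranched aldehyde 43 could not acquire from any bias of its own. The closest known reaction is the one-pot double allylboration of two aldehydes with a bifunctional γ-borylallylborane to give (Z)-1,5-syn-pent-2-ene-1,5-diols, used here as a three-component fragment union. It forms C19–C20 and C22–C23, two stereocentres and one olefin, and closes no ring. The selectivities needed are chemoselectivity between the aldehydes (secured by the order of addition and by the reactivity gap between the dialkylborane and the boronate), face selectivity at C19 (reagent and substrate matched) and axial placement in the second step (secured by the tetraphenylethylene glycol ester). The vinyl iodide, the acrylate, the silyl ethers and the C38 olefin are inert to allylboranes, and the buffered peroxide work-up cleaves only B–C and B–O bonds.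

Step 32
Reactants: 46 seco (Z)-ene-diol
Product: 47 deca-TBS macrolactone (42-membered ring; (2E,4Z)-dienoate; free O19-H and O23-H)
Conditions: Pd(OAc)2 (cat.), Bu4NCl, NaHCO3, DMF (high dilution), 50 °C
Reagents that add atoms: none
Why: Intramolecular Heck reaction under phosphine-free phase-transfer (Jeffery) conditions: oxidative addition to the vinyl iodide occurs with retention (4Z), carbopalladation of the acrylate at its terminal carbon (C3) and syn β-hydride elimination give the 2E olefin. The ring is closed end-on at C3–C4; free hydroxyls are tolerated, and bicarbonate is too weak a base to induce acyl transfer.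

Step 33
Reactants: 47 deca-TBS macrolactone
Product: 48 CNP0071908.1
Conditions: HF·pyridine, pyridine, THF, 0 → 25 °C
Reagents that add atoms: none
Why: Global desilylation under buffered acidic fluoride conditions; the medium is never basic, so the C41 ester does not migrate to O43 and the 4Z bond is not isomerised.

## Compound list

1 | propane-1,3-diol | OCCCO | starting material
2 | (4R,6R)-nona-1,8-diene-4,6-diol | C=CC[C@@H](O)C[C@H](O)CC=C | intermediate
3 | (4R,6R)-4,6-bis(TBSO)nona-1,8-diene | C=CC[C@@H](O[Si](C)(C)C(C)(C)C)C[C@H](O[Si](C)(C)C(C)(C)C)CC=C | intermediate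
4 | (3S,5S)-3,5-bis(TBSO)heptanedial | O=CC[C@@H](O[Si](C)(C)C(C)(C)C)C[C@H](O[Si](C)(C)C(C)(C)C)CC=O | intermediate
5 | (3R,5R)-3,5-bis(TBSO)heptane-1,7-diol | OCC[C@@H](O[Si](C)(C)C(C)(C)C)C[C@H](O[Si](C)(C)C(C)(C)C)CCO | intermediate
6 | (4S,6R,8R,10S)-6,8-bis(TBSO)trideca-1,12-diene-4,10-diol | C=CC[C@H](O)C[C@@H](O[Si](C)(C)C(C)(C)C)C[C@H](O[Si](C)(C)C(C)(C)C)C[C@@H](O)CC=C | intermediate
7 | (4S,6R,8R,10S)-4,6,8,10-tetrakis(TBSO)trideca-1,12-diene | C=CC[C@H](O[Si](C)(C)C(C)(C)C)C[C@@H](O[Si](C)(C)C(C)(C)C)C[C@H](O[Si](C)(C)C(C)(C)C)C[C@@H](O[Si](C)(C)C(C)(C)C)CC=C | intermediate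
8 | (3R,5S,7S,9R)-3,5,7,9-tetrakis(TBSO)undecanedial | O=CC[C@H](O[Si](C)(C)C(C)(C)C)C[C@@H](O[Si](C)(C)C(C)(C)C)C[C@H](O[Si](C)(C)C(C)(C)C)C[C@@H](O[Si](C)(C)C(C)(C)C)CC=O | intermediate
9 | (Z)-12-iodo-3,5,7,9-tetrakis(TBSO)tridec-11-enal | C/C(I)=C/C[C@H](O[Si](C)(C)C(C)(C)C)C[C@@H](O[Si](C)(C)C(C)(C)C)C[C@H](O[Si](C)(C)C(C)(C)C)C[C@@H](O[Si](C)(C)C(C)(C)C)CC=O | intermediate
10 | (Z)-15-iodo-6,8,10,12-tetrakis(TBSO)hexadeca-1,14-dien-4-ol | C/C(I)=C/C[C@H](O[Si](C)(C)C(C)(C)C)C[C@@H](O[Si](C)(C)C(C)(C)C)C[C@H](O[Si](C)(C)C(C)(C)C)C[C@@H](O[Si](C)(C)C(C)(C)C)C[C@H](O)CC=C | intermediate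
11 | (Z)-15-iodo-4,6,8,10,12-pentakis(TBSO)hexadeca-1,14-diene | C/C(I)=C/C[C@H](O[Si](C)(C)C(C)(C)C)C[C@@H](O[Si](C)(C)C(C)(C)C)C[C@H](O[Si](C)(C)C(C)(C)C)C[C@@H](O[Si](C)(C)C(C)(C)C)C[C@H](O[Si](C)(C)C(C)(C)C)CC=C | intermediate
12 | (Z)-14-iodo-3,5,7,9,11-pentakis(TBSO)pentadec-13-enal | C/C(I)=C/C[C@H](O[Si](C)(C)C(C)(C)C)C[C@@H](O[Si](C)(C)C(C)(C)C)C[C@H](O[Si](C)(C)C(C)(C)C)C[C@@H](O[Si](C)(C)C(C)(C)C)C[C@H](O[Si](C)(C)C(C)(C)C)CC=O | intermediate
13 | (Z)-17-iodo-3-methyl-6,8,10,12,14-pentakis(TBSO)octadeca-1,16-dien-4-ol (3,4-anti) | C/C(I)=C/C[C@H](O[Si](C)(C)C(C)(C)C)C[C@@H](O[Si](C)(C)C(C)(C)C)C[C@H](O[Si](C)(C)C(C)(C)C)C[C@@H](O[Si](C)(C)C(C)(C)C)C[C@H](O[Si](C)(C)C(C)(C)C)C[C@@H](O)[C@@H](C)C=C | intermediate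
14 | (Z)-17-iodo-3-methyl-4,6,8,10,12,14-hexakis(TBSO)octadeca-1,16-diene | C/C(I)=C/C[C@H](O[Si](C)(C)C(C)(C)C)C[C@@H](O[Si](C)(C)C(C)(C)C)C[C@H](O[Si](C)(C)C(C)(C)C)C[C@@H](O[Si](C)(C)C(C)(C)C)C[C@H](O[Si](C)(C)C(C)(C)C)C[C@@H](O[Si](C)(C)C(C)(C)C)[C@@H](C)C=C | intermediate
15 | west aldehyde, (Z)-16-iodo-2-methyl-3,5,7,9,11,13-hexakis(TBSO)heptadec-15-enal | C/C(I)=C/C[C@H](O[Si](C)(C)C(C)(C)C)C[C@@H](O[Si](C)(C)C(C)(C)C)C[C@H](O[Si](C)(C)C(C)(C)C)C[C@@H](O[Si](C)(C)C(C)(C)C)C[C@H](O[Si](C)(C)C(C)(C)C)C[C@@H](O[Si](C)(C)C(C)(C)C)[C@@H](C)C=O | intermediate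
16 | 6-bromohex-1-ene | C=CCCCCBr | starting material
17 | (R)-2-methyloxirane | C[C@@H]1CO1 | starting material
18 | hex-5-enylmagnesium bromide | C=CCCCC[Mg]Br | intermediate
19 | (R)-non-8-en-2-ol | C=CCCCCC[C@@H](C)O | intermediate
20 | (R)-2-(TBSO)non-8-ene | C=CCCCCC[C@@H](C)O[Si](C)(C)C(C)(C)C | intermediate
21 | (R)-7-(TBSO)octanal | O=CCCCCC[C@@H](C)O[Si](C)(C)C(C)(C)C | intermediate
22 | (3R,4R,10R)-10-(TBSO)-3-methylundec-1-en-4-ol | C=C[C@@H](C)[C@H](O)CCCCC[C@@H](C)O[Si](C)(C)C(C)(C)C | intermediate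
23 | (3R,4R,10R)-4,10-bis(TBSO)-3-methylundec-1-ene | C=C[C@@H](C)[C@H](O[Si](C)(C)C(C)(C)C)CCCCC[C@@H](C)O[Si](C)(C)C(C)(C)C | intermediate
24 | (2S,3R,9R)-3,9-bis(TBSO)-2-methyldecanal | O=C[C@@H](C)[C@H](O[Si](C)(C)C(C)(C)C)CCCCC[C@@H](C)O[Si](C)(C)C(C)(C)C | intermediate
25 | (4S,5R,6R,12R)-6,12-bis(TBSO)-5-methyltridec-1-yn-4-ol | C#CC[C@@H]([C@@H](C)[C@H](O[Si](C)(C)C(C)(C)C)CCCCC[C@@H](C)O[Si](C)(C)C(C)(C)C)O | intermediate
26 | cyclopentene | C1=CCCC1 | starting material
27 | 5,5-dimethoxypentanal | COC(OC)CCCC=O | intermediate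
28 | 7-bromoheptan-1-ol | OCCCCCCCBr | starting material
29 | 7-bromoheptanal | O=CCCCCCCBr | intermediate
30 | 3-bromoprop-1-yne | C#CCBr | starting material
31 | 1,1,2,2-tetraphenylethane-1,2-diol | OC(c1ccccc1)(c1ccccc1)C(O)(c1ccccc1)c1ccccc1 | starting material
32 | dimethyl propa-1,2-dienylboronate | C=C=CB(OC)OC | intermediate
33 | 4,4,5,5-tetraphenyl-2-(propa-1,2-dienyl)-1,3,2-dioxaborolane | C=C=CB1OC(c2ccccc2)(c2ccccc2)C(c2ccccc2)(c2ccccc2)O1 | intermediate
34 | (E)-[3-(4,4,5,5-tetraphenyl-1,3,2-dioxaborolan-2-yl)allyl]bis(isopinocampheyl)borane (Ipc from (+)-α-pinene) | C(/C=C/B1OC(c2ccccc2)(c2ccccc2)C(c2ccccc2)(c2ccccc2)O1)B([C@@H]1C[C@@H]2C[C@H]([C@H]1C)C2(C)C)[C@@H]1C[C@@H]2C[C@H]([C@H]1C)C2(C)C | intermediate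
35 | C31 bis(isopinocampheyl)borinate of the C30-boryl allylboronate from 29 (C31–O/C30–B anti) | BrCCCCCC[C@@H](OB([C@@H]1C[C@@H]2C[C@H]([C@H]1C)C2(C)C)[C@@H]1C[C@@H]2C[C@H]([C@H]1C)C2(C)C)[C@@H](B1OC(c2ccccc2)(c2ccccc2)C(c2ccccc2)(c2ccccc2)O1)C=C | intermediate
36 | (5S,9R,Z)-15-bromo-1,1-dimethoxypentadec-7-ene-5,9-diol | COC(OC)CCC[C@H](O)C/C=C\[C@H](O)CCCCCCBr | intermediate
37 | (5S,9R,Z)-15-bromo-5,9-bis(TBSO)-1,1-dimethoxypentadec-7-ene | COC(OC)CCC[C@H](O[Si](C)(C)C(C)(C)C)C/C=C\[C@H](O[Si](C)(C)C(C)(C)C)CCCCCCBr | intermediate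
38 | (5R,9R)-15-bromo-5,9-bis(TBSO)-1,1-dimethoxypentadecane | COC(OC)CCC[C@H](O[Si](C)(C)C(C)(C)C)CCC[C@H](O[Si](C)(C)C(C)(C)C)CCCCCCBr | intermediate
39 | dilithio derivative of 25 (lithium acetylide, lithium alkoxide) | [Li]C#CC[C@@H]([C@@H](C)[C@H](O[Si](C)(C)C(C)(C)C)CCCCC[C@@H](C)O[Si](C)(C)C(C)(C)C)O[Li] | intermediate
40 | C23–C50 alkynol (C23 dimethyl acetal, C38≡C39, free O41-H) | COC(OC)CCC[C@H](O[Si](C)(C)C(C)(C)C)CCC[C@H](O[Si](C)(C)C(C)(C)C)CCCCCCC#CC[C@@H]([C@@H](C)[C@H](O[Si](C)(C)C(C)(C)C)CCCCC[C@@H](C)O[Si](C)(C)C(C)(C)C)O | intermediate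
41 | C23–C50 (Z)-C38-alkenol (free O41-H) | COC(OC)CCC[C@H](O[Si](C)(C)C(C)(C)C)CCC[C@H](O[Si](C)(C)C(C)(C)C)CCCCCC/C=C\C[C@@H]([C@@H](C)[C@H](O[Si](C)(C)C(C)(C)C)CCCCC[C@@H](C)O[Si](C)(C)C(C)(C)C)O | intermediate
42 | C41 acrylate of 41 | COC(OC)CCC[C@H](O[Si](C)(C)C(C)(C)C)CCC[C@H](O[Si](C)(C)C(C)(C)C)CCCCCC/C=C\C[C@@H]([C@@H](C)[C@H](O[Si](C)(C)C(C)(C)C)CCCCC[C@@H](C)O[Si](C)(C)C(C)(C)C)OC(=O)C=C | intermediate
43 | east aldehyde (C23 aldehyde, C41 acrylate) | O=CCCC[C@H](O[Si](C)(C)C(C)(C)C)CCC[C@H](O[Si](C)(C)C(C)(C)C)CCCCCC/C=C\C[C@@H]([C@@H](C)[C@H](O[Si](C)(C)C(C)(C)C)CCCCC[C@@H](C)O[Si](C)(C)C(C)(C)C)OC(=O)C=C | intermediate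
44 | (E)-[3-(4,4,5,5-tetraphenyl-1,3,2-dioxaborolan-2-yl)allyl]bis(isopinocampheyl)borane (Ipc from (−)-α-pinene; enantiomer of 34) | C(/C=C/B1OC(c2ccccc2)(c2ccccc2)C(c2ccccc2)(c2ccccc2)O1)B([C@H]1C[C@H]2C[C@@H]([C@@H]1C)C2(C)C)[C@H]1C[C@H]2C[C@@H]([C@@H]1C)C2(C)C | intermediate
45 | C19 bis(isopinocampheyl)borinate of the C20-boryl allylboronate from 15 (C19–O/C20–B anti) | C/C(I)=C/C[C@H](O[Si](C)(C)C(C)(C)C)C[C@@H](O[Si](C)(C)C(C)(C)C)C[C@H](O[Si](C)(C)C(C)(C)C)C[C@@H](O[Si](C)(C)C(C)(C)C)C[C@H](O[Si](C)(C)C(C)(C)C)C[C@@H](O[Si](C)(C)C(C)(C)C)[C@@H](C)[C@H](OB([C@H]1C[C@H]2C[C@@H]([C@@H]1C)C2(C)C)[C@H]1C[C@H]2C[C@@H]([C@@H]1C)C2(C)C)[C@H](B1OC(c2ccccc2)(c2ccccc2)C(c2ccccc2)(c2ccccc2)O1)C=C | intermediate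
46 | seco (Z)-ene-diol (C4 vinyl iodide, C41 acrylate, free O19-H and O23-H) | C/C(I)=C/C[C@H](O[Si](C)(C)C(C)(C)C)C[C@@H](O[Si](C)(C)C(C)(C)C)C[C@H](O[Si](C)(C)C(C)(C)C)C[C@@H](O[Si](C)(C)C(C)(C)C)C[C@H](O[Si](C)(C)C(C)(C)C)C[C@@H](O[Si](C)(C)C(C)(C)C)[C@@H](C)[C@H](O)/C=C\C[C@H](O)CCC[C@H](O[Si](C)(C)C(C)(C)C)CCC[C@H](O[Si](C)(C)C(C)(C)C)CCCCCC/C=C\C[C@@H]([C@@H](C)[C@H](O[Si](C)(C)C(C)(C)C)CCCCC[C@@H](C)O[Si](C)(C)C(C)(C)C)OC(=O)C=C | intermediate
47 | deca-TBS macrolactone | CC1=C/C[C@H](O[Si](C)(C)C(C)(C)C)C[C@@H](O[Si](C)(C)C(C)(C)C)C[C@H](O[Si](C)(C)C(C)(C)C)C[C@@H](O[Si](C)(C)C(C)(C)C)C[C@H](O[Si](C)(C)C(C)(C)C)C[C@@H](O[Si](C)(C)C(C)(C)C)[C@@H](C)[C@H](O)/C=C\C[C@H](O)CCC[C@H](O[Si](C)(C)C(C)(C)C)CCC[C@H](O[Si](C)(C)C(C)(C)C)CCCCCC/C=C\C[C@@H]([C@@H](C)[C@H](O[Si](C)(C)C(C)(C)C)CCCCC[C@@H](C)O[Si](C)(C)C(C)(C)C)OC(=O)\C=C\1 | intermediate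
48 | CNP0071908.1 | CC1=C/C[C@H](O)C[C@@H](O)C[C@H](O)C[C@@H](O)C[C@H](O)C[C@@H](O)[C@@H](C)[C@H](O)/C=C\C[C@H](O)CCC[C@H](O)CCC[C@H](O)CCCCCC/C=C\C[C@@H]([C@@H](C)[C@H](O)CCCCC[C@@H](C)O)OC(=O)\C=C\1 | target

## Step count and risk

Total step count: 33. Longest linear sequence: 16 steps (steps 1–13 and 31–33, from propane-1,3-diol).

**Step 31 (key step).** The likeliest failure is loss of axial preference in the second allylboration, which gives the (E)-olefin with the opposite C23 configuration. A slow second addition of the hindered secondary allylboronate to 43 would also allow boratropic scrambling or protodeboronation of 45. Incomplete face control at C19 is the third concern.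

The fallback uses only known reactions and sets out from 15 and 43. Vinylmagnesium bromide adds to 15 under Felkin control (the minor epimer is separated) to give the C19 vinyl carbinol F1. B-Allylbis(isopinocampheyl)borane made from (−)-Ipc2BOMe adds to 43 to give the C23 allyl carbinol F2. F1 is silylated with iPr2SiCl2/imidazole and the chlorosilane is quenched with F2 to give the mixed diisopropylsilylene ketal F3. The Heck closure of step 32 then gives the macrocycle F4, which removes the acrylate before any ruthenium carbene is present. Ring-closing metathesis with second-generation Grubbs catalyst RuCl2(=CHPh)(PCy3)(H2IMes) closes the eight-membered dioxasilocine F5, whose ring size enforces the (Z)-C20=C21 geometry. HF·pyridine removes the tether together with the TBS groups, and the route is rejoined at 48.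

**Step 32.** At the dilution a 42-membered closure needs, carbopalladation may be slower than decay of the ligand-free catalyst. Re-addition of the palladium hydride could also erode the 4Z geometry, and competing intermolecular coupling is possible.

The fallback replaces the carbopalladation by a transmetalation-based closure and sets out from 41. Esterification with (E)-3-(tributylstannyl)acrylic acid (2,4,6-trichlorobenzoyl chloride, Et3N, DMAP) gives the stannyl acrylate F6. Acetal hydrolysis as in step 30 gives the aldehyde F7. Union with 15 and 33 exactly as in step 31 gives the seco vinyl iodide–vinylstannane F8. An intramolecular Stille coupling (Pd2(dba)3, AsPh3, DMF, 25 °C) forms C3–C4 and returns to the route at 47.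

**Step 7.** Mono-olefination of the dialdehyde is statistical by design. What may go wrong beyond that is over-olefination, β-elimination of silyloxide from the sensitive dialdehyde by the basic ylide, and loss of unreacted 8 on recovery.

The fallback moves the differentiation to the robust diene 7. A single dihydroxylation with a deficiency of OsO4/N-methylmorpholine N-oxide gives the mono-diol F9, which is trivially separated from unchanged 7 (recycled) and from tetraol. NaIO4 cleaves F9 to the aldehyde–alkene F10, which can now be olefinated with an excess of the Stork–Zhao ylide to give the iodoalkene F11. Lemieux–Johnson cleavage of the remaining terminal olefin, as in step 10, returns to the route at 9.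

**Step 27.** Deprotonation and elimination of the bromide by the basic dianion, or incomplete alkylation of a precious 1:1 pair, would cut the yield of the fragment union. The face selectivity of step 20 is bypassed by the same fallback.

The fallback reverses the polarity and sets out from 23 and 38. Epoxidation of 23 with m-chloroperbenzoic acid, followed by hydrolytic kinetic resolution of the epimeric terminal epoxides with (R,R)-(salen)Co(OAc) and water, leaves the (2R)-epoxide F12. Displacement of the bromide of 38 with lithium acetylide–ethylenediamine in DMSO gives the terminal alkyne F13. Its lithium acetylide (n-BuLi, BF3·OEt2, THF, −78 °C) opens F12 at C40 and returns to the route at 40 with O41 free.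

**Step 4.** The transient β-silyloxy aldehydes of the second two-directional allylation may eliminate under the basic, hot conditions, or catalyst control may be incomplete at one terminus. The fallback changes the oxidation level and the reagent class. Step 3 is stopped after Me2S, and dialdehyde 4 is treated with B-allylbis(isopinocampheyl)borane from (−)-Ipc2BOMe and allylmagnesium bromide (Si-face attack at both termini, −78 °C, peroxide work-up), which gives 6 directly and needs no new compound.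

## Further compounds

F1 | step 31 | C19 vinyl carbinol from 15 | C/C(I)=C/C[C@H](O[Si](C)(C)C(C)(C)C)C[C@@H](O[Si](C)(C)C(C)(C)C)C[C@H](O[Si](C)(C)C(C)(C)C)C[C@@H](O[Si](C)(C)C(C)(C)C)C[C@H](O[Si](C)(C)C(C)(C)C)C[C@@H](O[Si](C)(C)C(C)(C)C)[C@@H](C)[C@H](O)C=C
F2 | step 31 | C23 allyl carbinol from 43 | C=CC[C@H](O)CCC[C@H](O[Si](C)(C)C(C)(C)C)CCC[C@H](O[Si](C)(C)C(C)(C)C)CCCCCC/C=C\C[C@@H]([C@@H](C)[C@H](O[Si](C)(C)C(C)(C)C)CCCCC[C@@H](C)O[Si](C)(C)C(C)(C)C)OC(=O)C=C
F3 | step 31 | mixed diisopropylsilylene ketal of F1 (O19) and F2 (O23) | C/C(I)=C/C[C@H](O[Si](C)(C)C(C)(C)C)C[C@@H](O[Si](C)(C)C(C)(C)C)C[C@H](O[Si](C)(C)C(C)(C)C)C[C@@H](O[Si](C)(C)C(C)(C)C)C[C@H](O[Si](C)(C)C(C)(C)C)C[C@@H](O[Si](C)(C)C(C)(C)C)[C@@H](C)[C@H](O[Si](C(C)C)(C(C)C)O[C@@H](CC=C)CCC[C@H](O[Si](C)(C)C(C)(C)C)CCC[C@H](O[Si](C)(C)C(C)(C)C)CCCCCC/C=C\C[C@@H]([C@@H](C)[C@H](O[Si](C)(C)C(C)(C)C)CCCCC[C@@H](C)O[Si](C)(C)C(C)(C)C)OC(=O)C=C)C=C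
F4 | step 31 | Heck macrocycle of F3 ((2E,4Z)-dienoate, silylene ketal, two terminal olefins) | CC1=C/C[C@H](O[Si](C)(C)C(C)(C)C)C[C@@H](O[Si](C)(C)C(C)(C)C)C[C@H](O[Si](C)(C)C(C)(C)C)C[C@@H](O[Si](C)(C)C(C)(C)C)C[C@H](O[Si](C)(C)C(C)(C)C)C[C@@H](O[Si](C)(C)C(C)(C)C)[C@@H](C)[C@H](O[Si](C(C)C)(C(C)C)O[C@@H](CC=C)CCC[C@H](O[Si](C)(C)C(C)(C)C)CCC[C@H](O[Si](C)(C)C(C)(C)C)CCCCCC/C=C\C[C@@H]([C@@H](C)[C@H](O[Si](C)(C)C(C)(C)C)CCCCC[C@@H](C)O[Si](C)(C)C(C)(C)C)OC(=O)\C=C\1)C=C
F5 | step 31 | bicyclic macrolactone with eight-membered (Z)-dioxasilocine bridging O19 and O23 | CC1=C/C[C@H](O[Si](C)(C)C(C)(C)C)C[C@@H](O[Si](C)(C)C(C)(C)C)C[C@H](O[Si](C)(C)C(C)(C)C)C[C@@H](O[Si](C)(C)C(C)(C)C)C[C@H](O[Si](C)(C)C(C)(C)C)C[C@@H](O[Si](C)(C)C(C)(C)C)[C@@H](C)[C@@H]2O[Si](C(C)C)(C(C)C)O[C@@H](C/C=C\2)CCC[C@H](O[Si](C)(C)C(C)(C)C)CCC[C@H](O[Si](C)(C)C(C)(C)C)CCCCCC/C=C\C[C@@H]([C@@H](C)[C@H](O[Si](C)(C)C(C)(C)C)CCCCC[C@@H](C)O[Si](C)(C)C(C)(C)C)OC(=O)\C=C\1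
F6 | step 32 | (E)-3-(tributylstannyl)acrylate of 41 | COC(OC)CCC[C@H](O[Si](C)(C)C(C)(C)C)CCC[C@H](O[Si](C)(C)C(C)(C)C)CCCCCC/C=C\C[C@@H]([C@@H](C)[C@H](O[Si](C)(C)C(C)(C)C)CCCCC[C@@H](C)O[Si](C)(C)C(C)(C)C)OC(=O)/C=C/[Sn](CCCC)(CCCC)CCCC
F7 | step 32 | C23 aldehyde from F6 | O=CCCC[C@H](O[Si](C)(C)C(C)(C)C)CCC[C@H](O[Si](C)(C)C(C)(C)C)CCCCCC/C=C\C[C@@H]([C@@H](C)[C@H](O[Si](C)(C)C(C)(C)C)CCCCC[C@@H](C)O[Si](C)(C)C(C)(C)C)OC(=O)/C=C/[Sn](CCCC)(CCCC)CCCC
F8 | step 32 | seco (Z)-ene-diol with C4 vinyl iodide and C41 (E)-stannylacrylate | C/C(I)=C/C[C@H](O[Si](C)(C)C(C)(C)C)C[C@@H](O[Si](C)(C)C(C)(C)C)C[C@H](O[Si](C)(C)C(C)(C)C)C[C@@H](O[Si](C)(C)C(C)(C)C)C[C@H](O[Si](C)(C)C(C)(C)C)C[C@@H](O[Si](C)(C)C(C)(C)C)[C@@H](C)[C@H](O)/C=C\C[C@H](O)CCC[C@H](O[Si](C)(C)C(C)(C)C)CCC[C@H](O[Si](C)(C)C(C)(C)C)CCCCCC/C=C\C[C@@H]([C@@H](C)[C@H](O[Si](C)(C)C(C)(C)C)CCCCC[C@@H](C)O[Si](C)(C)C(C)(C)C)OC(=O)/C=C/[Sn](CCCC)(CCCC)CCCC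
F9 | step 7 | mono-diol of 7 (C4′,C5-diol, both C5 epimers; C15 olefin intact) | OCC(O)C[C@H](O[Si](C)(C)C(C)(C)C)C[C@@H](O[Si](C)(C)C(C)(C)C)C[C@H](O[Si](C)(C)C(C)(C)C)C[C@@H](O[Si](C)(C)C(C)(C)C)CC=C
F10 | step 7 | C5 aldehyde with C15 terminal olefin | O=CC[C@H](O[Si](C)(C)C(C)(C)C)C[C@@H](O[Si](C)(C)C(C)(C)C)C[C@H](O[Si](C)(C)C(C)(C)C)C[C@@H](O[Si](C)(C)C(C)(C)C)CC=C
F11 | step 7 | (Z)-iodoalkene with C15 terminal olefin | C/C(I)=C/C[C@H](O[Si](C)(C)C(C)(C)C)C[C@@H](O[Si](C)(C)C(C)(C)C)C[C@H](O[Si](C)(C)C(C)(C)C)C[C@@H](O[Si](C)(C)C(C)(C)C)CC=C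
F12 | step 27 | (2R)-2-[(2R,3R,9R)-3,9-bis(TBSO)decan-2-yl]oxirane (C40–C41 epoxide) | C1O[C@@H]1[C@@H](C)[C@H](O[Si](C)(C)C(C)(C)C)CCCCC[C@@H](C)O[Si](C)(C)C(C)(C)C
F13 | step 27 | C23–C39 terminal alkyne (C23 dimethyl acetal) | COC(OC)CCC[C@H](O[Si](C)(C)C(C)(C)C)CCC[C@H](O[Si](C)(C)C(C)(C)C)CCCCCCC#C
F0 | step 4 | none | none
A1 | alternative 1 | seco acid, all hydroxyls except O41 as TBS ethers | OC(=O)/C=C/C(C)=C\C[C@H](O[Si](C)(C)C(C)(C)C)C[C@@H](O[Si](C)(C)C(C)(C)C)C[C@H](O[Si](C)(C)C(C)(C)C)C[C@@H](O[Si](C)(C)C(C)(C)C)C[C@H](O[Si](C)(C)C(C)(C)C)C[C@@H](O[Si](C)(C)C(C)(C)C)[C@@H](C)[C@H](O[Si](C)(C)C(C)(C)C)/C=C\C[C@H](O[Si](C)(C)C(C)(C)C)CCC[C@H](O[Si](C)(C)C(C)(C)C)CCC[C@H](O[Si](C)(C)C(C)(C)C)CCCCCC/C=C\C[C@@H]([C@@H](C)[C@H](O[Si](C)(C)C(C)(C)C)CCCCC[C@@H](C)O[Si](C)(C)C(C)(C)C)O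
A2 | alternative 2 | diyne ester (methyl-capped alkynes at C38 and C39) | CC#CC[C@@H]([C@@H](C)[C@H](O[Si](C)(C)C(C)(C)C)CCCCC[C@@H](C)O[Si](C)(C)C(C)(C)C)OC(=O)/C=C/C(C)=C\C[C@H](O[Si](C)(C)C(C)(C)C)C[C@@H](O[Si](C)(C)C(C)(C)C)C[C@H](O[Si](C)(C)C(C)(C)C)C[C@@H](O[Si](C)(C)C(C)(C)C)C[C@H](O[Si](C)(C)C(C)(C)C)C[C@@H](O[Si](C)(C)C(C)(C)C)[C@@H](C)[C@H](O[Si](C)(C)C(C)(C)C)/C=C\C[C@H](O[Si](C)(C)C(C)(C)C)CCC[C@H](O[Si](C)(C)C(C)(C)C)CCC[C@H](O[Si](C)(C)C(C)(C)C)CCCCCCC#CC
A3 | alternative 2 | macrocyclic C38≡C39 alkyne | O=C1/C=C/C(C)=C\C[C@H](O[Si](C)(C)C(C)(C)C)C[C@@H](O[Si](C)(C)C(C)(C)C)C[C@H](O[Si](C)(C)C(C)(C)C)C[C@@H](O[Si](C)(C)C(C)(C)C)C[C@H](O[Si](C)(C)C(C)(C)C)C[C@@H](O[Si](C)(C)C(C)(C)C)[C@@H](C)[C@H](O[Si](C)(C)C(C)(C)C)/C=C\C[C@H](O[Si](C)(C)C(C)(C)C)CCC[C@H](O[Si](C)(C)C(C)(C)C)CCC[C@H](O[Si](C)(C)C(C)(C)C)CCCCCCC#CC[C@@H]([C@@H](C)[C@H](O[Si](C)(C)C(C)(C)C)CCCCC[C@@H](C)O[Si](C)(C)C(C)(C)C)O1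
A4 | alternative 3 | (2R,4R)-1,2:4,5-diepoxypentane | C1O[C@@H]1C[C@@H]1CO1
A5 | alternative 3 | C2-symmetric bis-dithiane diol (C5–C19 skeleton without the C18 methyl) | C=CC[C@H](O[Si](C)(C)C(C)(C)C)CC1(SCCCS1)C[C@H](O)C[C@@H](O)CC1(SCCCS1)C[C@@H](O[Si](C)(C)C(C)(C)C)CC=C
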